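**Retrosynthetic overview**

1. The last steps put the acetate on one ring oxygen (freed from a TIPS ether) and then free the other by hydrogenolysis of a benzyl ether; the two oxygens are already different in the purchased arene.
2. Key disconnection: the bond between the benzylic CH2 (chain C1) and the carbinol carbon (chain C2). Both carbons come in as nucleophiles, C1 as the C–B bond of a benzyl pinacol boronate and C2 as the enantioenriched α-lithiated carbamate of tridecan-1-ol. They are joined by a 1,2-metallate shift, and oxidation of the C–B bond gives the C2 carbinol.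
3. Enabling feature: C2 is the only stereocenter, a secondary carbinol carbon whose own oxygen, as the N,N-diisopropylcarbamate, first directs the enantioselective α-lithiation and then leaves. Its neighbour C1 is a benzylic CH2 on C5 of the benzene-1,3-diol ring and is easily carried as a C–B bond; the etherified ring oxygens are inert to the carbanion.
4. Rings: the benzene ring is the only ring; it is bought and no ring is formed.
5. Fragments: aryl ester → benzyl alcohol → benzyl bromide → benzyl boronate; tridecan-1-ol → carbamate.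

Key step: step 6

Remark: rotation about the aryl–CH2 bond makes the two ring oxygens equivalent, so the mono-acetate is a single compound; methyl 3-(benzyloxy)-5-hydroxybenzoate is taken as a catalogue compound.

**Route**

Step 1
Reactants: 1 tridecan-1-ol
Product: 2 tridecyl N,N-diisopropylcarbamate
Conditions: i-Pr2NCOCl (1.2 equiv), Et3N (1.5 equiv), CH2Cl2, reflux
Reagents that add atoms: N,N-diisopropylcarbamoyl chloride, CC(C)N(C(C)C)C(Cl)=O
Why: Carbamoylation of a primary alcohol with a carbamoyl chloride should proceed cleanly and installs the hindered carbamate that directs α-lithiation.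

Step 2
Reactants: 3 methyl 3-(benzyloxy)-5-hydroxybenzoate
Product: 4 methyl 3-(benzyloxy)-5-[(triisopropylsilyl)oxy]benzoate
Conditions: TIPSCl (1.2 equiv), imidazole (2.5 equiv), DMF, rt
Reagents that add atoms: chlorotriisopropylsilane, CC(C)[Si](Cl)(C(C)C)C(C)C
Why: Imidazole-mediated silylation of a phenol should give an aryl TIPS ether that tolerates hydride, Pd/KOAc, an organolithium at −78 °C and brief alkaline peroxide.

Step 3
Reactants: 4 methyl 3-(benzyloxy)-5-[(triisopropylsilyl)oxy]benzoate
Product: 5 {3-(benzyloxy)-5-[(triisopropylsilyl)oxy]phenyl}methanol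
Conditions: i-Bu2AlH (2.5 equiv), CH2Cl2, −78 to 0 °C; aq. KNaC4H4O6 (potassium sodium tartrate) work-up
Reagents that add atoms: none
Why: Hydride reduction of an aryl ester to the benzylic alcohol should leave the benzyl and silyl ethers untouched.

Step 4
Reactants: 5 {3-(benzyloxy)-5-[(triisopropylsilyl)oxy]phenyl}methanol
Product: 6 [3-(benzyloxy)-5-(bromomethyl)phenoxy]triisopropylsilane
Conditions: CBr4 (1.3 equiv), PPh3 (1.3 equiv), CH2Cl2, 0 °C to rt
Reagents that add atoms: carbon tetrabromide, BrC(Br)(Br)Br
Why: The Appel reaction converts the primary benzylic alcohol to the bromide under neutral conditions, and the meta oxygens do not make the bromide prone to ionisation.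

Step 5
Reactants: 6 [3-(benzyloxy)-5-(bromomethyl)phenoxy]triisopropylsilane
Product: 7 2-{3-(benzyloxy)-5-[(triisopropylsilyl)oxy]benzyl}-4,4,5,5-tetramethyl-1,3,2-dioxaborolane
Conditions: B2pin2 (1.2 equiv), Pd(dba)2 (3 mol %), (4-MeOC6H4)3P (6 mol %), KOAc (1.5 equiv), toluene, 50 °C
Reagents that add atoms: bis(pinacolato)diboron, CC1(C)OB(B2OC(C)(C)C(C)(C)O2)OC1(C)C
Why: Miyaura-type borylation of a benzylic halide (oxidative addition of C–Br to zerovalent palladium, acetate-assisted transmetalation with the diboron, reductive elimination) should give the benzyl boronate.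

Step 6
Reactants: 2 tridecyl N,N-diisopropylcarbamate; 7 2-{3-(benzyloxy)-5-[(triisopropylsilyl)oxy]benzyl}-4,4,5,5-tetramethyl-1,3,2-dioxaborolane
Product: 11 (2S)-1-{3-(benzyloxy)-5-[(triisopropylsilyl)oxy]phenyl}tetradecan-2-ol, via lithiated carbamate 8 (not isolated), via boronate complex 9 (not isolated), via secondary boronic ester 10 (not isolated)
Conditions: 2 (1.5 equiv), (+)-sparteine (1.4 equiv), s-BuLi (1.4 equiv), Et2O, −78 °C, 5 h; 7 (1.0 equiv) in Et2O, −78 °C, 1 h; MgBr2·OEt2 (2 equiv), −78 °C to reflux, 16 h; then 2 M NaOH, 30 % H2O2, THF, 0 °C to rt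
Reagents that add atoms: hydrogen peroxide, OO (carbinol oxygen); sec-butyllithium, CCC(C)[Li] (only the lithium of 8 and 9)
Why: (+)-Sparteine·s-BuLi removes the pro-R α-hydrogen of 2 under direction by the carbamate carbonyl to give the configurationally stable (R)-lithio carbamate 8, which adds to the boron of 7 with retention to give boronate complex 9; MgBr2 then promotes an antiperiplanar 1,2-shift of the benzyl group from boron to carbon with loss of the carbamate and inversion, and the (S)-boronic ester 10 is oxidised by alkaline H2O2 with retention. The closest known reaction type is the lithiation–borylation of Hoppe-type primary alkyl carbamates with pinacol boronic esters, a reagent-controlled Matteson-type homologation. No ring is closed. The single new stereocenter is set by the chiral diamine alone (choice of the enantiotopic proton, then retention, inversion, retention), so the (S) configuration follows from using (+)-sparteine. The step needs the carbanion to attack boron faster than it deprotonates the benzylic C–H of 7; this is secured by the empty orbital on boron at −78 °C, by the absence of any acidic or electrophilic group in 7 (both phenols are ethers) and by keeping 2 in slight excess over s-BuLi so that no free alkyllithium remains. In one flask the step joins the two fragments, sets the only stereocenter and installs the carbinol oxygen.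

Step 7
Reactants: 11 (2S)-1-{3-(benzyloxy)-5-[(triisopropylsilyl)oxy]phenyl}tetradecan-2-ol
Product: 12 3-(benzyloxy)-5-[(2S)-2-hydroxytetradecyl]phenol
Conditions: Bu4NF (1.1 equiv), AcOH (1.1 equiv), THF, 0 °C to rt
Reagents that add atoms: none
Why: Buffered fluoride cleaves the aryl silyl ether selectively, and the carbinol center is not touched.

Step 8
Reactants: 12 3-(benzyloxy)-5-[(2S)-2-hydroxytetradecyl]phenol
Product: 13 3-(benzyloxy)-5-[(2S)-2-hydroxytetradecyl]phenyl acetate
Conditions: Ac2O (1.05 equiv), Et3N (1.2 equiv), CH2Cl2, −20 to 0 °C, no DMAP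
Reagents that add atoms: acetic anhydride, CC(=O)OC(C)=O
Why: Chemoselective O-acetylation should occur at the phenol, which is deprotonated by the amine and acylated far faster than the hindered secondary alcohol when no acyl-transfer catalyst is present.

Step 9
Reactants: 13 3-(benzyloxy)-5-[(2S)-2-hydroxytetradecyl]phenyl acetate
Product: 14 3-hydroxy-5-[(2S)-2-hydroxytetradecyl]phenyl acetate
Conditions: H2 (1 atm), Pd/C (10 %), EtOAc, rt
Reagents that add atoms: none
Why: Hydrogenolysis of the benzyl aryl ether under neutral, aprotic conditions should leave the aryl acetate and the homobenzylic (not benzylic) carbinol intact.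

**Compound list**

1 | tridecan-1-ol | CCCCCCCCCCCCCO | starting material
2 | tridecyl N,N-diisopropylcarbamate | CCCCCCCCCCCCCOC(=O)N(C(C)C)C(C)C | intermediate
3 | methyl 3-(benzyloxy)-5-hydroxybenzoate | COC(=O)c1cc(O)cc(OCc2ccccc2)c1 | starting material
4 | methyl 3-(benzyloxy)-5-[(triisopropylsilyl)oxy]benzoate | COC(=O)c1cc(OCc2ccccc2)cc(O[Si](C(C)C)(C(C)C)C(C)C)c1 | intermediate
5 | {3-(benzyloxy)-5-[(triisopropylsilyl)oxy]phenyl}methanol | OCc1cc(OCc2ccccc2)cc(O[Si](C(C)C)(C(C)C)C(C)C)c1 | intermediate
6 | [3-(benzyloxy)-5-(bromomethyl)phenoxy]triisopropylsilane | BrCc1cc(OCc2ccccc2)cc(O[Si](C(C)C)(C(C)C)C(C)C)c1 | intermediate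
7 | 2-{3-(benzyloxy)-5-[(triisopropylsilyl)oxy]benzyl}-4,4,5,5-tetramethyl-1,3,2-dioxaborolane | CC1(C)OB(Cc2cc(OCc3ccccc3)cc(O[Si](C(C)C)(C(C)C)C(C)C)c2)OC1(C)C | intermediate
8 | (1R)-1-lithiotridecyl N,N-diisopropylcarbamate, present as its (+)-sparteine complex | CCCCCCCCCCCC[C@@H]([Li])OC(=O)N(C(C)C)C(C)C | intermediate
9 | lithium boronate complex of 8 with 7, (R) at the carbamate-bearing carbon | CCCCCCCCCCCC[C@@H]([B-]1(Cc2cc(OCc3ccccc3)cc(O[Si](C(C)C)(C(C)C)C(C)C)c2)OC(C)(C)C(C)(C)O1)OC(=O)N(C(C)C)C(C)C.[Li+] | intermediate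
10 | 2-[(2S)-1-{3-(benzyloxy)-5-[(triisopropylsilyl)oxy]phenyl}tetradecan-2-yl]-4,4,5,5-tetramethyl-1,3,2-dioxaborolane | CCCCCCCCCCCC[C@H](B1OC(C)(C)C(C)(C)O1)Cc1cc(OCc2ccccc2)cc(O[Si](C(C)C)(C(C)C)C(C)C)c1 | intermediate
11 | (2S)-1-{3-(benzyloxy)-5-[(triisopropylsilyl)oxy]phenyl}tetradecan-2-ol | CCCCCCCCCCCC[C@H](O)Cc1cc(OCc2ccccc2)cc(O[Si](C(C)C)(C(C)C)C(C)C)c1 | intermediate
12 | 3-(benzyloxy)-5-[(2S)-2-hydroxytetradecyl]phenol | CCCCCCCCCCCC[C@H](O)Cc1cc(O)cc(OCc2ccccc2)c1 | intermediate
13 | 3-(benzyloxy)-5-[(2S)-2-hydroxytetradecyl]phenyl acetate | CCCCCCCCCCCC[C@H](O)Cc1cc(OCc2ccccc2)cc(OC(C)=O)c1 | intermediate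
14 | 3-hydroxy-5-[(2S)-2-hydroxytetradecyl]phenyl acetate | CCCCCCCCCCCC[C@H](O)Cc1cc(O)cc(OC(C)=O)c1 | target

**Summary**

Total step count: 9. Longest linear sequence: 8 steps (3 to 14, steps 2 to 9); step 1 is the one-step branch to 2.

Steps most likely to fail:

1. Step 6. The lithiated carbamate may deprotonate the benzylic C–H of the boronate instead of adding to boron, the 1,2-shift may stall, or the enantiotopic deprotonation may be less selective than usual. The fallback sets out from 7 and returns at 11, making the same bond by auxiliary-controlled Matteson homologation. Transesterification of 7 with (+)-pinanediol, (1S,2S,3R,5S)-pinane-2,3-diol (Et2O, rt), should give the (+)-pinanediol 3-(benzyloxy)-5-[(triisopropylsilyl)oxy]benzylboronate F1. Insertion of LiCHCl2 (from CH2Cl2 and n-BuLi, THF, −100 °C, then ZnCl2, to rt) should give the (1S)-1-chloro-2-arylethyl pinanediol boronate F2 under control of the diol. C12H25MgBr (THF, −78 °C to rt) should displace chloride with inversion through a borate 1,2-shift to give the (2S)-1-aryltetradecan-2-yl pinanediol boronate F3. Oxidation with NaOH/H2O2 (retention) should give 11.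

2. Step 8. Chemoselectivity may be lost, with acetyl transfer to the secondary alcohol or double acetylation. The fallback sets out from 11 and returns at 14, masking the carbinol before the phenol is freed. O-benzylation of 11 (NaH, BnBr, Bu4NI, THF, 0 °C to rt) should give {3-(benzyloxy)-5-[(2S)-2-(benzyloxy)tetradecyl]phenoxy}triisopropylsilane F4. Bu4NF/AcOH should give 3-(benzyloxy)-5-[(2S)-2-(benzyloxy)tetradecyl]phenol F5. Acetylation without any selectivity demand (Ac2O, pyridine, DMAP, CH2Cl2) should give 3-(benzyloxy)-5-[(2S)-2-(benzyloxy)tetradecyl]phenyl acetate F6. Hydrogenolysis of both benzyl ethers (H2, Pd(OH)2/C, EtOAc) should give 14.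

3. Step 5. The benzylpalladium intermediate may homocouple to the bibenzyl, or product 7 may cross-couple with unreacted 6. The fallback sets out from 6 and returns at 7, reversing the polarity of the benzyl unit. Mg turnings and pinacolborane in THF at rt under Barbier conditions should form {3-(benzyloxy)-5-[(triisopropylsilyl)oxy]benzyl}magnesium bromide F7, which is trapped at boron as it forms to give 7.

**Further compounds**

F1 | step 6 | (+)-pinanediol 3-(benzyloxy)-5-[(triisopropylsilyl)oxy]benzylboronate | C[C@@]1(O3)[C@H](OB3Cc4cc(OCc5ccccc5)cc(O[Si](C(C)C)(C(C)C)C(C)C)c4)C[C@@H]2C[C@H]1C2(C)C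
F2 | step 6 | (+)-pinanediol (1S)-1-chloro-2-{3-(benzyloxy)-5-[(triisopropylsilyl)oxy]phenyl}ethylboronate | C[C@@]1(O3)[C@H](OB3[C@H](Cl)Cc4cc(OCc5ccccc5)cc(O[Si](C(C)C)(C(C)C)C(C)C)c4)C[C@@H]2C[C@H]1C2(C)C
F3 | step 6 | (+)-pinanediol (2S)-1-{3-(benzyloxy)-5-[(triisopropylsilyl)oxy]phenyl}tetradecan-2-ylboronate | C[C@@]1(O3)[C@H](OB3[C@@H](CCCCCCCCCCCC)Cc4cc(OCc5ccccc5)cc(O[Si](C(C)C)(C(C)C)C(C)C)c4)C[C@@H]2C[C@H]1C2(C)C
F4 | step 8 | {3-(benzyloxy)-5-[(2S)-2-(benzyloxy)tetradecyl]phenoxy}triisopropylsilane | CCCCCCCCCCCC[C@H](OCc1ccccc1)Cc1cc(OCc2ccccc2)cc(O[Si](C(C)C)(C(C)C)C(C)C)c1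
F5 | step 8 | 3-(benzyloxy)-5-[(2S)-2-(benzyloxy)tetradecyl]phenol | CCCCCCCCCCCC[C@H](OCc1ccccc1)Cc1cc(O)cc(OCc2ccccc2)c1
F6 | step 8 | 3-(benzyloxy)-5-[(2S)-2-(benzyloxy)tetradecyl]phenyl acetate | CCCCCCCCCCCC[C@H](OCc1ccccc1)Cc1cc(OCc2ccccc2)cc(OC(C)=O)c1
F7 | step 5 | {3-(benzyloxy)-5-[(triisopropylsilyl)oxy]benzyl}magnesium bromide | Br[Mg]Cc1cc(OCc2ccccc2)cc(O[Si](C(C)C)(C(C)C)C(C)C)c1
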